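Retrosynthesis: the two benzyl ethers on O5 and O7 are removed first. Then the aryl ketone bond C4–C4a of ring C is cut, then the O3–acyl bond, then the aryl ether bond O1–C2.
Forward: a trans-3-phenylglycidate supplies C2, C3, C4 and ring B in one piece. Ring A is attached through O1 by epoxide opening, the side-chain ester is put on O3, ring C is closed last by acylation of ring A, and the benzyl groups are then removed.
Enabling feature: ring A is a phloroglucinol nucleus (O1, O5 and O7 mutually meta). In the 3,5-bis(benzyloxy)phenoxy precursor the two carbons ortho to O1 are equivalent, and each is ortho or para to all three oxygens. The tethered carboxyl carbon C4 can therefore close only the six-membered ring C, as one regioisomer, under acid mild enough for the benzylic ether and the ester.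
Stereochemistry: C3 (R) is the untouched C2 of the (2R,3S)-glycidate. C2 (R) arises by SN2 inversion at the benzylic epoxide carbon; this anti opening becomes the 2,3-trans ring. The (S) centre of the ester is bought in the anhydride.
Helpers: benzyl ethers on O5 and O7 (removed in the last step) and a trifluoroacetyl mixed anhydride as activating group (lost in the ring closure).

Key step: step 3

Assumption: methyl (2R,3S)-3-phenylglycidate is bought as the resolved trans enantiomer, and 3,5-bis(benzyloxy)phenol and (2S)-2-methylbutanoic anhydride are catalogue compounds.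

Step 1
Reactants: 1 methyl (2R,3S)-3-phenyloxirane-2-carboxylate; 2 3,5-bis(benzyloxy)phenol
Product: 4 (2R,3R)-3-[3,5-bis(benzyloxy)phenoxy]-2-hydroxy-3-phenylpropanoic acid, via hydroxy ester 3 (not isolated)
Conditions: 2 (1.1 equiv), Cs2CO3 (0.3 equiv), DMF, 60 °C; then LiOH·H2O (2 equiv), THF/H2O, 0 °C to rt; 1 M HCl to pH 3
Reagents that add atoms: lithium hydroxide, [Li+].[OH-]
Why: Phenoxide opening of a 2,3-epoxy ester (SN2 epoxide phenolysis) should take place at the benzylic carbon, remote from the ester, with inversion, so that the (3S) epoxide carbon becomes the (3R) aryl ether carbon (later C2) while the (2R) carbinol carbon (later C3) is untouched; the cold saponification in the same flask frees the carboxyl group without touching either centre.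

Step 2
Reactants: 4 (2R,3R)-3-[3,5-bis(benzyloxy)phenoxy]-2-hydroxy-3-phenylpropanoic acid; 5 (2S)-2-methylbutanoic anhydride
Product: 6 (2R,3R)-3-[3,5-bis(benzyloxy)phenoxy]-2-{[(2S)-2-methylbutanoyl]oxy}-3-phenylpropanoic acid
Conditions: 5 (1.5 equiv), DMAP (0.1 equiv), pyridine/CH2Cl2, 0 °C to rt; then H2O; 1 M HCl wash
Reagents that add atoms: none
Why: DMAP-catalysed acylation of the secondary alcohol by the symmetrical anhydride (nucleophilic catalysis through the N-acylpyridinium ion) should give the ester with no new stereocentre, the (S) centre coming unchanged from the anhydride, and any mixed anhydride formed at the carboxyl group is hydrolysed in the aqueous quench.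

Step 3
Reactants: 6 (2R,3R)-3-[3,5-bis(benzyloxy)phenoxy]-2-{[(2S)-2-methylbutanoyl]oxy}-3-phenylpropanoic acid
Product: 8 (2R,3R)-5,7-bis(benzyloxy)-4-oxo-2-phenyl-3,4-dihydro-2H-chromen-3-yl (2S)-2-methylbutanoate, via acyl trifluoroacetate 7 (not isolated)
Conditions: (CF3CO)2O (2 equiv), CH2Cl2, 0 °C to rt
Reagents that add atoms: none
Why: Trifluoroacetic anhydride turns the carboxyl group into the acyl trifluoroacetate 7, an acylium equivalent that is attacked by the ring A carbon ortho to the ether oxygen (electrophilic aromatic substitution through a Wheland intermediate, then loss of a proton and of trifluoroacetate). The closest known reaction type is the intramolecular Friedel–Crafts acylation of 3-aryloxypropanoic acids to chroman-4-ones through mixed trifluoroacetic anhydrides. Ring C closes in the 6-exo-trig mode, the only ring size the O–C–C tether allows. No stereocentre is formed: C2 and C3 come in with the substrate, and the anti arrangement of the chain becomes the trans-diequatorial 2-phenyl/3-acyloxy pattern of the ring. The step needs regioselectivity on ring A and preference for ring closure over C-trifluoroacetylation and over ionisation of the benzylic C–O bond; the first is secured by the symmetry of the phloroglucinol ring (both ortho carbons equivalent, the para carbon out of reach), the second by the tethered acyl group sitting next to a ring activated by three oxygens, so that closure should run at 0 °C without a Lewis acid, and by the two electron-withdrawing groups beside the benzylic carbon. The acid-only medium avoids enolisation, so the configuration at the carbon next to the carboxyl group and the side-chain ester should be kept.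

Step 4
Reactants: 8 (2R,3R)-5,7-bis(benzyloxy)-4-oxo-2-phenyl-3,4-dihydro-2H-chromen-3-yl (2S)-2-methylbutanoate
Product: 9 (2R,3R)-5,7-dihydroxy-4-oxo-2-phenyl-3,4-dihydro-2H-chromen-3-yl (2S)-2-methylbutanoate
Conditions: H2 (1 atm), 10% Pd/C, EtOAc/MeOH, rt
Reagents that add atoms: none
Why: Hydrogenolysis of the two aryl benzyl ethers on palladium should free O5 and O7 under neutral conditions that leave the ester, the aryl ketone and the cyclic benzylic ether O1–C2 untouched, as is usual in the debenzylation of protected dihydroflavonols, and no stereocentre is affected.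

Compound list
1 | methyl (2R,3S)-3-phenyloxirane-2-carboxylate (methyl trans-3-phenylglycidate) | COC(=O)[C@@H]1O[C@H]1c1ccccc1 | starting material
2 | 3,5-bis(benzyloxy)phenol | Oc1cc(OCc2ccccc2)cc(OCc2ccccc2)c1 | starting material
3 | methyl (2R,3R)-3-[3,5-bis(benzyloxy)phenoxy]-2-hydroxy-3-phenylpropanoate | O[C@@H](C(=O)OC)[C@H](Oc1cc(OCc2ccccc2)cc(OCc2ccccc2)c1)c1ccccc1 | intermediate
4 | (2R,3R)-3-[3,5-bis(benzyloxy)phenoxy]-2-hydroxy-3-phenylpropanoic acid | O[C@@H](C(=O)O)[C@H](Oc1cc(OCc2ccccc2)cc(OCc2ccccc2)c1)c1ccccc1 | intermediate
5 | (2S)-2-methylbutanoic anhydride | CC[C@H](C)C(=O)OC(=O)[C@@H](C)CC | starting material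
6 | (2R,3R)-3-[3,5-bis(benzyloxy)phenoxy]-2-{[(2S)-2-methylbutanoyl]oxy}-3-phenylpropanoic acid | CC[C@H](C)C(=O)O[C@@H](C(=O)O)[C@H](Oc1cc(OCc2ccccc2)cc(OCc2ccccc2)c1)c1ccccc1 | intermediate
7 | mixed anhydride of 6 with trifluoroacetic acid (acyl trifluoroacetate) | CC[C@H](C)C(=O)O[C@@H](C(=O)OC(=O)C(F)(F)F)[C@H](Oc1cc(OCc2ccccc2)cc(OCc2ccccc2)c1)c1ccccc1 | intermediate
8 | (2R,3R)-5,7-bis(benzyloxy)-4-oxo-2-phenyl-3,4-dihydro-2H-chromen-3-yl (2S)-2-methylbutanoate | CC[C@H](C)C(=O)O[C@H]1C(=O)c2c(OCc3ccccc3)cc(OCc3ccccc3)cc2O[C@@H]1c1ccccc1 | intermediate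
9 | (2R,3R)-5,7-dihydroxy-4-oxo-2-phenyl-3,4-dihydro-2H-chromen-3-yl (2S)-2-methylbutanoate | CC[C@H](C)C(=O)O[C@H]1C(=O)c2c(O)cc(O)cc2O[C@@H]1c1ccccc1 | target

Total step count: 4. Longest linear sequence: 4 steps (1 to 4 to 6 to 8 to 9).

Steps most likely to fail

Step 3. The acid medium may ionise the benzylic C–O bond with help from the neighbouring 2-methylbutanoate carbonyl, which would cost ring A or the C2 configuration, or the activated acid may lose configuration at the adjacent carbon. The fallback changes the order of events, so that ring C is closed before the chiral ester is present. It sets out from 4. Excess trifluoroacetic anhydride in CH2Cl2 at 0 °C should give the O-trifluoroacetylated mixed anhydride F1, whose trifluoroacetoxy group is a poor participating group and disfavours benzylic ionisation. F1 should close in the same flask to (2R,3R)-5,7-bis(benzyloxy)-4-oxo-2-phenyl-3,4-dihydro-2H-chromen-3-yl trifluoroacetate F2. Brief methanolysis (MeOH, NaHCO3, 0 °C) should give (2R,3R)-5,7-bis(benzyloxy)-3-hydroxy-2-phenyl-2,3-dihydro-4H-chromen-4-one F3. Esterification of its 3-hydroxyl with 5 and DMAP in CH2Cl2 comes back to the route at 8.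

Step 1. The opening may suffer from attack at the wrong epoxide carbon, partial loss of configuration at the benzylic carbon through a cation-like opening, C-alkylation by the ambident phenoxide, or base-induced elimination from the hydroxy ester. The fallback opens an epoxy alcohol, which has no enolisable ester, and adjusts the oxidation level afterwards. It sets out from 1. NaBH4 in MeOH/THF at 0 °C should reduce the ester to [(2S,3S)-3-phenyloxiran-2-yl]methanol F4. The sodium salt of 2 in aqueous NaOH/1,4-dioxane at 70 °C should open F4 at the benzylic carbon with inversion, as is precedented for 3-phenylglycidol and phenols, to give (2S,3R)-3-[3,5-bis(benzyloxy)phenoxy]-3-phenylpropane-1,2-diol F5. Selective oxidation of the primary alcohol with TEMPO (cat.) and PhI(OAc)2 in MeCN/H2O comes back to the route at 4.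

Step 2. Activation of the free carboxyl group as a mixed anhydride may lead to esterification between molecules of 4, or to elimination of the aryloxide from the activated acid. The fallback acylates while the carboxyl group is still masked. It sets out from 3, isolated by stopping step 1 before the hydroxide is added. Acylation of 3 with 5 and DMAP in CH2Cl2 should give methyl (2R,3R)-3-[3,5-bis(benzyloxy)phenoxy]-2-{[(2S)-2-methylbutanoyl]oxy}-3-phenylpropanoate F6. The methyl group is then removed by SN2 dealkylation with LiI in refluxing EtOAc, which attacks the methyl carbon and should leave the secondary ester alone. Acid work-up comes back to the route at 6.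

Further compounds
F1 | step 3 | (2R,3R)-3-[3,5-bis(benzyloxy)phenoxy]-3-phenyl-2-(trifluoroacetoxy)propanoic trifluoroacetic anhydride | FC(F)(F)C(=O)O[C@@H](C(=O)OC(=O)C(F)(F)F)[C@H](Oc1cc(OCc2ccccc2)cc(OCc2ccccc2)c1)c1ccccc1
F2 | step 3 | (2R,3R)-5,7-bis(benzyloxy)-4-oxo-2-phenyl-3,4-dihydro-2H-chromen-3-yl trifluoroacetate | FC(F)(F)C(=O)O[C@H]1C(=O)c2c(OCc3ccccc3)cc(OCc3ccccc3)cc2O[C@@H]1c1ccccc1
F3 | step 3 | (2R,3R)-5,7-bis(benzyloxy)-3-hydroxy-2-phenyl-2,3-dihydro-4H-chromen-4-one | O[C@H]1C(=O)c2c(OCc3ccccc3)cc(OCc3ccccc3)cc2O[C@@H]1c1ccccc1
F4 | step 1 | [(2S,3S)-3-phenyloxiran-2-yl]methanol | OC[C@@H]1O[C@H]1c1ccccc1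
F5 | step 1 | (2S,3R)-3-[3,5-bis(benzyloxy)phenoxy]-3-phenylpropane-1,2-diol | O[C@@H](CO)[C@H](Oc1cc(OCc2ccccc2)cc(OCc2ccccc2)c1)c1ccccc1
F6 | step 2 | methyl (2R,3R)-3-[3,5-bis(benzyloxy)phenoxy]-2-{[(2S)-2-methylbutanoyl]oxy}-3-phenylpropanoate | CC[C@H](C)C(=O)O[C@@H](C(=O)OC)[C@H](Oc1cc(OCc2ccccc2)cc(OCc2ccccc2)c1)c1ccccc1
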